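The route rests on cutting the bond between C1 of the styryl guaiacyl ring (ring D) and the outer alkene carbon. This is a final Mizoroki–Heck union of 4-iodoguaiacol with the terminal =CH2 of a C5-vinyl group on the benzo ring (ring A) of an (R)-configured 4-arylchroman-2-one. In one operation, on three free phenols and the intact lactone (ring B), it makes the last C–C bond, sets the E-alkene and delivers the target without protecting groups. It exploits the peri relationship of C4 and C5: the pseudoaxial C4-aryl (ring C) screens the inner vinyl carbon, leaving only the terminus open. C4 is set beforehand by rhodium-catalysed asymmetric 1,4-arylation of 5-bromo-7-hydroxycoumarin.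

Key step: step 5

Assumption: chroman-2-one numbering is used (O1, C2 carbonyl, C3, C4, C4a, C5 to C8, C8a). The sense of induction of (R)-SEGPHOS is taken from the parent coumarin series, where the (R)-ligand gives the (R)-4-arylchroman-2-one with the same priority order at C4 (C4a > aryl > C3 > H).

Step 1
Reactants: 1 5-bromoresorcinol
Product: 3 2-bromo-4,6-dihydroxybenzaldehyde, via aryl iminium chloride 2 (not isolated)
Conditions: POCl3, DMF, 0 °C to rt; then H2O, 50 °C
Reagents that add atoms: N,N-dimethylformamide CN(C)C=O; water O
Why: Vilsmeier–Haack formylation, in which the chloroiminium ion attacks the resorcinol para to one OH and ortho to the other (as in the formylation of orcinol, the position between the two OH groups stays untouched) and water hydrolyses the iminium salt, so the substitution pattern of ring A is fixed without ambiguity.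

Step 2
Reactants: 3 2-bromo-4,6-dihydroxybenzaldehyde; 4 ethyl (triphenylphosphoranylidene)acetate
Product: 6 5-bromo-7-hydroxycoumarin, via ethyl 2-bromo-4,6-dihydroxycinnamate 5 (not isolated)
Conditions: PhNEt2, reflux (about 215 °C), N2
Reagents that add atoms: none
Why: Wittig olefination with the stabilised ylide is followed in the same flask by thermal E-to-Z isomerisation and lactonisation of the o-hydroxycinnamate with loss of ethanol, the standard one-flask coumarin synthesis from salicylaldehydes, and only the OH ortho to the side chain can close the six-membered ring B.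

Step 3
Reactants: 6 5-bromo-7-hydroxycoumarin; 7 4-hydroxy-3-methoxyphenylboronic acid (excess, added in portions)
Product: 8 (R)-5-bromo-7-hydroxy-4-(4-hydroxy-3-methoxyphenyl)chroman-2-one
Conditions: Rh(acac)(C2H4)2 (3 mol %), (R)-SEGPHOS (3.3 mol %), 1,4-dioxane/H2O 10:1, 60 °C
Reagents that add atoms: none
Why: Hayashi–Miyaura asymmetric 1,4-addition, a reaction type established for coumarins, in which the aryl-rhodium species held by (R)-SEGPHOS adds across C3=C4 from one face (perpendicular to the ring plane, hence little hindered by the in-plane peri bromine) and hydrolysis of the oxa-π-allyl rhodium gives the (R)-centre at C4, while the base-free medium keeps 7-OH protonated and the C–Br bond is inert to monovalent rhodium.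

Step 4
Reactants: 8 (R)-5-bromo-7-hydroxy-4-(4-hydroxy-3-methoxyphenyl)chroman-2-one
Product: 9 (R)-7-hydroxy-4-(4-hydroxy-3-methoxyphenyl)-5-vinylchroman-2-one
Conditions: tributyl(vinyl)stannane, Pd(PPh3)4 (5 mol %), BHT (cat), 1,4-dioxane, 100 °C
Reagents that add atoms: tributyl(vinyl)stannane C=C[Sn](CCCC)(CCCC)CCCC
Why: Migita–Kosugi–Stille vinylation of the aryl bromide, whose neutral, base-free conditions leave ring B, both phenols and C4 untouched and give no opening for base-assisted C–H palladation of ring C by the aryl-palladium species at C5.

Step 5
Reactants: 9 (R)-7-hydroxy-4-(4-hydroxy-3-methoxyphenyl)-5-vinylchroman-2-one; 10 4-iodo-2-methoxyphenol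
Product: 11 (R)-7-hydroxy-4-(4-hydroxy-3-methoxyphenyl)-5-[(E)-2-(4-hydroxy-3-methoxyphenyl)ethenyl]chroman-2-one (CNP0277187.1)
Conditions: Pd(OAc)2 (5 mol %), P(o-tol)3 (12 mol %), Et3N, MeCN, 80 °C, argon, exclusion of light
Reagents that add atoms: none
Why: Mizoroki–Heck reaction: zerovalent palladium formed in situ inserts into the C–I bond of 10, the aryl-palladium iodide binds the C5-vinyl group of 9, syn-carbopalladation puts ring D on the terminal carbon and palladium on the benzylic carbon, and bond rotation followed by syn-β-hydride elimination releases the stilbene while Et3N takes up HI. The closest known reaction type is the Heck synthesis of resveratrol-type hydroxystilbenes from styrenes and iodophenols. No ring is closed and no stereocentre is made; the (R)-centre at C4 is only carried through, since its hydrogen is not acidic towards Et3N and C4 bears no leaving group. Regioselectivity for the terminal carbon is needed and is secured by the neutral iodide pathway and by the peri C4 substituent, whose pseudoaxial ring C crowds the inner vinyl carbon. E-geometry is needed and follows from the less eclipsed rotamer in the β-hydride elimination, with ring A and ring D anti. Chemoselectivity is secured because the C–I bond of 10 is the only carbon–halogen bond present, the phenols are not arylated without a strong base, and the medium holds no nucleophile that could open ring B.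

Compound list
1 | 5-bromoresorcinol (5-bromobenzene-1,3-diol) | Oc1cc(O)cc(Br)c1 | starting material
2 | (2-bromo-4,6-dihydroxybenzylidene)dimethyliminium chloride | C[N+](C)=Cc1c(O)cc(O)cc1Br.[Cl-] | intermediate
3 | 2-bromo-4,6-dihydroxybenzaldehyde | O=Cc1c(O)cc(O)cc1Br | intermediate
4 | ethyl (triphenylphosphoranylidene)acetate | CCOC(=O)C=P(c1ccccc1)(c1ccccc1)c1ccccc1 | starting material
5 | ethyl (E)-3-(2-bromo-4,6-dihydroxyphenyl)acrylate | CCOC(=O)/C=C/c1c(O)cc(O)cc1Br | intermediate
6 | 5-bromo-7-hydroxycoumarin (5-bromo-7-hydroxy-2H-chromen-2-one) | O=c1ccc2c(Br)cc(O)cc2o1 | intermediate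
7 | 4-hydroxy-3-methoxyphenylboronic acid | COc1cc(B(O)O)ccc1O | starting material
8 | (R)-5-bromo-7-hydroxy-4-(4-hydroxy-3-methoxyphenyl)chroman-2-one | Brc1cc(O)cc2c1[C@@H](c1ccc(O)c(OC)c1)CC(=O)O2 | intermediate
9 | (R)-7-hydroxy-4-(4-hydroxy-3-methoxyphenyl)-5-vinylchroman-2-one | C=Cc1cc(O)cc2c1[C@@H](c1ccc(O)c(OC)c1)CC(=O)O2 | intermediate
10 | 4-iodo-2-methoxyphenol (4-iodoguaiacol) | COc1cc(I)ccc1O | starting material
11 | (R)-7-hydroxy-4-(4-hydroxy-3-methoxyphenyl)-5-[(E)-2-(4-hydroxy-3-methoxyphenyl)ethenyl]chroman-2-one | COc1cc(/C=C/c2cc(O)cc3c2[C@@H](c2ccc(O)c(OC)c2)CC(=O)O3)ccc1O | target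

Total step count: 5. Longest linear sequence: 5 steps (1 → 3 → 6 → 8 → 9 → 11).

Steps most likely to fail

Step 3. Insertion of the C3=C4 bond of the electron-rich, peri-substituted coumarin into the aryl–rhodium bond may be slower than protodeboronation of 7. The peri bromine may also lower the facial selectivity. The fallback separates C–C bond formation from stereoinduction.
- It sets out from 6. An oxidative boron-Heck arylation with 7 (Pd(OAc)2, 1,10-phenanthroline, O2, DMF, 80 °C) can be forced, because no stereocentre is at stake. It would give the flat 5-bromo-7-hydroxy-4-(4-hydroxy-3-methoxyphenyl)coumarin F1.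
- An asymmetric copper hydride 1,4-reduction follows (Cu(OAc)2·H2O, DTBM-SEGPHOS, excess diethoxymethylsilane, t-BuOH, toluene). The ligand enantiomer is chosen so that hydride reaches the face of C4 that gives R. This step only has to deliver the small hydride to C4, and it comes back to the route at 8.

Step 5. Several processes may stall the coupling or erode the product:
- phenoxide binding to palladium,
- amine-induced opening and oligomerisation of ring B,
- air or light degradation of the p-hydroxystilbene at 80 °C.

The fallback replaces the Heck manifold by a base-free cross-coupling that joins the same two carbon atoms.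
- It sets out from 8. A Stille coupling with an excess of (E)-1,2-bis(tributylstannyl)ethene (Pd(PPh3)4, 1,4-dioxane, 90 °C) would give (R)-7-hydroxy-4-(4-hydroxy-3-methoxyphenyl)-5-[(E)-2-(tributylstannyl)ethenyl]chroman-2-one F2.
- A second Stille coupling with 10 (Pd2(dba)3, AsPh3, CuI, DMF, rt to 40 °C) proceeds with retention of the alkene geometry and comes back at 11.

Step 4. Oxidative addition at the hindered C5–Br bond next to the C4 substituent may be slow. That would allow protodebromination or thermal polymerisation of the vinyl product. The fallback installs the vinyl group before the stereocentre.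
- It sets out from 6. The Stille vinylation is run on the flat, robust coumarin and gives 7-hydroxy-5-vinylcoumarin F3.
- The Hayashi–Miyaura addition of 7 under the conditions of step 3 then attacks the enoate in preference to the styrene-type alkene and comes back at 9.

Further compounds
F1 | step 3 | 5-bromo-7-hydroxy-4-(4-hydroxy-3-methoxyphenyl)coumarin | COc1cc(-c2cc(=O)oc3cc(O)cc(Br)c23)ccc1O
F2 | step 5 | (R)-7-hydroxy-4-(4-hydroxy-3-methoxyphenyl)-5-[(E)-2-(tributylstannyl)ethenyl]chroman-2-one | CCCC[Sn](CCCC)(CCCC)/C=C/c1cc(O)cc2c1[C@@H](c1ccc(O)c(OC)c1)CC(=O)O2
F3 | step 4 | 7-hydroxy-5-vinylcoumarin | C=Cc1cc(O)cc2oc(=O)ccc12
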